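**Strategy.** The hexamer (ring A: butyrylfilicinic ring; rings B–E: butyrylphloroglucinols; ring F: C-methyl ring) is disconnected at the bond between the ring B–ring C bridging CH2 and its ring B carbon. That CH2 sits on a ring C carbon flanked by two C–OH carbons, so a (dimethylamino)methyl group there releases an ortho-quinone methide on warming; the ring B carbon between two hydroxyls is the only unsubstituted ring carbon of the A–B dimer. One protecting-group-free thermal step thus joins the rings C–F tetramer Mannich base with the A–B dimer. The tetramer is grown from ring F by the same Mannich/elimination–addition cycle, each intermediate having one free ring carbon.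

Key step: step 9

Remark: the target has no stereocentre, so no stereochemical control is needed; every compound is written in the enol/keto tautomer of the target SMILES.

Step 1
Reactants: 1 phloroglucinol (benzene-1,3,5-triol)
Product: 2 phlorobutyrophenone
Conditions: butyryl chloride (1.0 equiv), AlCl3 (3.5 equiv), PhNO2/CH2Cl2, 0 °C to 50 °C; ice/aq. HCl
Reagents that add atoms: butyryl chloride, CCCC(=O)Cl
Why: Friedel–Crafts acylation of the symmetrical triol should give a single regioisomer because all three ring carbons are equivalent, and the chelated aryl ketone deactivates the ring towards a second acylation.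

Step 2
Reactants: 2 phlorobutyrophenone
Product: 3 butyrylfilicinic acid
Conditions: MeI (2.2 equiv), NaOMe (3 equiv), MeOH, 0 °C to rt; aq. HCl
Reagents that add atoms: methyl iodide, CI
Why: Dearomatising double C-methylation of the phloroglucinol polyanion with MeI (the classical entry to acylfilicinic acids) should place both methyl groups on one of the two equivalent free ring carbons, and the β-triketone acid is separated from mono- and trimethylated congeners by crystallisation.

Step 3
Reactants: 3 butyrylfilicinic acid; 2 phlorobutyrophenone (5 equiv)
Product: 5 norflavaspidic acid BB (rings A–B dimer), via filicinic Mannich base 4 (not isolated)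
Conditions: Me2NCH2NMe2 (1.0 equiv), THF, rt, evaporate; then 2 (5 equiv), 1,4-dioxane, 80 °C, Ar
Reagents that add atoms: bis(dimethylamino)methane, CN(C)CN(C)C
Why: Mannich aminomethylation should occur at the only C–H of the enolised triketone ring, and on heating the Mannich base loses dimethylamine in an elimination–addition (Michael/Friedel–Crafts) sequence in which one of the two equivalent free ring carbons of 2 adds to the exocyclic methylene, the excess of 2 suppressing double alkylation.

Step 4
Reactants: 6 2-methylphloroglucinol (2-methylbenzene-1,3,5-triol)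
Product: 7 ring F monomer 1-(2,4,6-trihydroxy-3-methylphenyl)butan-1-one
Conditions: butyryl chloride (1.0 equiv), AlCl3 (3.5 equiv), PhNO2/CH2Cl2, 0 °C to 50 °C; ice/aq. HCl
Reagents that add atoms: butyryl chloride, CCCC(=O)Cl
Why: Friedel–Crafts acylation of 2-methylphloroglucinol, whose two free ring carbons are equivalent, should give one regioisomer and stop at the monoketone.

Step 5
Reactants: 7 ring F monomer; 2 phlorobutyrophenone (5 equiv)
Product: 9 rings E–F dimer, via ring F Mannich base 8 (not isolated)
Conditions: Me2NCH2NMe2 (1.0 equiv), THF, rt, evaporate; then 2 (5 equiv), 1,4-dioxane, 80 °C, Ar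
Reagents that add atoms: bis(dimethylamino)methane, CN(C)CN(C)C
Why: The Mannich reaction takes the single free ring carbon of 7, and thermal elimination–addition of the aminomethyl arm (o-quinone methide Friedel–Crafts alkylation) to one of the two equivalent free carbons of 2, used in excess so that each molecule of 2 is alkylated once, should give the dimer with exactly one free ring carbon on ring E.

Step 6
Reactants: 9 rings E–F dimer; 2 phlorobutyrophenone (5 equiv)
Product: 11 rings D–E–F trimer, via dimer Mannich base 10 (not isolated)
Conditions: Me2NCH2NMe2 (1.0 equiv), THF, rt, evaporate; then 2 (5 equiv), 1,4-dioxane, 80 °C, Ar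
Reagents that add atoms: bis(dimethylamino)methane, CN(C)CN(C)C
Why: The same Mannich/elimination–addition cycle should be regiospecific because 9 has only one unsubstituted ring carbon (ring E), and the excess monomer 2, which differs greatly in size from the product, captures the o-quinone methide once and is removed easily.

Step 7
Reactants: 11 rings D–E–F trimer; 2 phlorobutyrophenone (5 equiv)
Product: 13 rings C–D–E–F tetramer, via trimer Mannich base 12 (not isolated)
Conditions: Me2NCH2NMe2 (1.0 equiv), THF, rt, evaporate; then 2 (5 equiv), 1,4-dioxane, 80 °C, Ar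
Reagents that add atoms: bis(dimethylamino)methane, CN(C)CN(C)C
Why: A third Mannich/elimination–addition cycle at the only free ring carbon of 11 (ring D) should attach ring C through a new methylene bridge and leave one free carbon on ring C, the excess of 2 again suppressing double alkylation.

Step 8
Reactants: 13 rings C–D–E–F tetramer
Product: 14 tetramer Mannich base carrying CH2NMe2 on ring C
Conditions: Me2NCH2NMe2 (1.05 equiv), THF, 0 °C to rt; evaporate, triturate with Et2O
Reagents that add atoms: bis(dimethylamino)methane, CN(C)CN(C)C
Why: Mannich reaction of the iminium ion formed in situ at the only unsubstituted aromatic carbon of the molecule (ring C, flanked by two OH groups) should be regiospecific and give the zwitterionic Mannich base, which is isolated without heating.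

Step 9
Reactants: 14 tetramer Mannich base; 5 norflavaspidic acid BB (2 equiv)
Product: 16 CNP0309827.0 (rings A–B–C–D–E–F hexamer), via ring C o-quinone methide 15 (not isolated)
Conditions: 5 (2 equiv), 1,4-dioxane, 70–80 °C, Ar sweep; dilute aq. HCl work-up
Reagents that add atoms: none
Why: Warming the zwitterionic Mannich base 14 should expel dimethylamine in an E1cB-type elimination to give the ring C o-quinone methide 15, and the ring B carbon of 5 that lies between two hydroxyl-bearing carbons adds to its exocyclic CH2 in a vinylogous Michael (Friedel–Crafts-type) step, after which tautomerisation restores both aromatic rings. The closest known reaction type is the Mannich-base/o-quinone methide alkylation used to build methylene-bridged acylphloroglucinol dimers. No ring is closed and no stereocentre is created, the target being achiral. The step needs cross-coupling in place of self-condensation and a single site of attack: 14 has no unsubstituted ring carbon, 5 has exactly one, and ring A is fully substituted, so only the wanted C–C bond can form irreversibly while O-alkylation is reversible. Excess 5, the lowest workable temperature and removal of the amine in the argon stream should limit ipso attack at existing bridges.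

**Compound list**

1 | phloroglucinol (benzene-1,3,5-triol) | Oc1cc(O)cc(O)c1 | starting material
2 | phlorobutyrophenone, 1-(2,4,6-trihydroxyphenyl)butan-1-one | CCCC(=O)c1c(O)cc(O)cc1O | intermediate
3 | butyrylfilicinic acid, 2-butanoyl-3,5-dihydroxy-4,4-dimethylcyclohexa-2,5-dien-1-one | CCCC(=O)C1=C(O)C(C)(C)C(O)=CC1=O | intermediate
4 | filicinic Mannich base, 2-butanoyl-6-[(dimethylamino)methyl]-3,5-dihydroxy-4,4-dimethylcyclohexa-2,5-dien-1-one | CCCC(=O)C1=C(O)C(C)(C)C(O)=C(CN(C)C)C1=O | intermediate
5 | norflavaspidic acid BB (rings A–B), 2-butanoyl-6-[(3-butanoyl-2,4,6-trihydroxyphenyl)methyl]-3,5-dihydroxy-4,4-dimethylcyclohexa-2,5-dien-1-one | CCCC(=O)C1=C(O)C(C)(C)C(O)=C(Cc2c(O)cc(O)c(C(=O)CCC)c2O)C1=O | intermediate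
6 | 2-methylphloroglucinol (2-methylbenzene-1,3,5-triol) | Cc1c(O)cc(O)cc1O | starting material
7 | ring F monomer, 1-(2,4,6-trihydroxy-3-methylphenyl)butan-1-one | CCCC(=O)c1c(O)cc(O)c(C)c1O | intermediate
8 | ring F Mannich base, 1-{3-[(dimethylamino)methyl]-2,4,6-trihydroxy-5-methylphenyl}butan-1-one | CCCC(=O)c1c(O)c(C)c(O)c(CN(C)C)c1O | intermediate
9 | rings E–F dimer, 1-{3-[(3-butanoyl-2,4,6-trihydroxy-5-methylphenyl)methyl]-2,4,6-trihydroxyphenyl}butan-1-one | CCCC(=O)c1c(O)cc(O)c(Cc2c(O)c(C)c(O)c(C(=O)CCC)c2O)c1O | intermediate
10 | dimer Mannich base, 1-{3-[(3-butanoyl-2,4,6-trihydroxy-5-methylphenyl)methyl]-5-[(dimethylamino)methyl]-2,4,6-trihydroxyphenyl}butan-1-one | CCCC(=O)c1c(O)c(CN(C)C)c(O)c(Cc2c(O)c(C)c(O)c(C(=O)CCC)c2O)c1O | intermediate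
11 | rings D–E–F trimer: dimer 9 carrying a (3-butanoyl-2,4,6-trihydroxyphenyl)methyl group (ring D, one C–H left) on the former free carbon of ring E | CCCC(=O)c1c(O)cc(O)c(Cc2c(O)c(Cc3c(O)c(C)c(O)c(C(=O)CCC)c3O)c(O)c(C(=O)CCC)c2O)c1O | intermediate
12 | trimer Mannich base: 11 with a (dimethylamino)methyl group on the free carbon of ring D | CCCC(=O)c1c(O)c(CN(C)C)c(O)c(Cc2c(O)c(Cc3c(O)c(C)c(O)c(C(=O)CCC)c3O)c(O)c(C(=O)CCC)c2O)c1O | intermediate
13 | rings C–D–E–F tetramer: trimer 11 carrying a (3-butanoyl-2,4,6-trihydroxyphenyl)methyl group (ring C, one C–H left) on the former free carbon of ring D | CCCC(=O)c1c(O)cc(O)c(Cc2c(O)c(Cc3c(O)c(Cc4c(O)c(C)c(O)c(C(=O)CCC)c4O)c(O)c(C(=O)CCC)c3O)c(O)c(C(=O)CCC)c2O)c1O | intermediate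
14 | tetramer Mannich base: 13 with a (dimethylamino)methyl group on the free carbon of ring C | CCCC(=O)c1c(O)c(CN(C)C)c(O)c(Cc2c(O)c(Cc3c(O)c(Cc4c(O)c(C)c(O)c(C(=O)CCC)c4O)c(O)c(C(=O)CCC)c3O)c(O)c(C(=O)CCC)c2O)c1O | intermediate
15 | ring C o-quinone methide: 14 after loss of dimethylamine, exocyclic C=CH2 on a cyclohexadienone ring C | C=C1C(=O)C(C(=O)CCC)=C(O)C(Cc2c(O)c(Cc3c(O)c(Cc4c(O)c(C)c(O)c(C(=O)CCC)c4O)c(O)c(C(=O)CCC)c3O)c(O)c(C(=O)CCC)c2O)=C1O | intermediate
16 | CNP0309827.0, methylene-bridged hexamer rings A–B–C–D–E–F | CCCC(=O)C1=C(O)C(C)(C)C(O)=C(Cc2c(O)c(Cc3c(O)c(Cc4c(O)c(Cc5c(O)c(Cc6c(O)c(C)c(O)c(C(=O)CCC)c6O)c(O)c(C(=O)CCC)c5O)c(O)c(C(=O)CCC)c4O)c(O)c(C(=O)CCC)c3O)c(O)c(C(=O)CCC)c2O)C1=O | target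

**Total step count:** 9

**Longest linear sequence:** 6 steps (6 → 7 → 9 → 11 → 13 → 14 → 16, that is steps 4 to 9; the branch 1 → 2 that feeds step 5 is equally long)

**Steps most likely to fail**

First, the key step (step 9). The methylene bridges may redistribute by ipso attack and retro-Friedel–Crafts cleavage, in particular with loss of the filicinic ring A from 5, and 14 may self-condense, because the mixture is warm and contains liberated amine. The fallback introduces the labile ring A last and makes the large fragment the nucleophile. It sets out from 14, which is heated with a tenfold excess of 2 (1,4-dioxane, 80 °C) to give the rings B–C–D–E–F pentamer F1 with one free carbon on ring B. F1 is then alkylated by the highly reactive filicinic Mannich base 4 (prepared from 3 as in the first stage of step 3) in 1,4-dioxane at 40–50 °C, which comes back to the route at 16.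

Second, step 7. In the third consecutive heating cycle the long trimer Mannich base may fragment by bridge exchange before it is trapped, the incoming monomer may be alkylated at both of its free carbons, and the homologues may fail to separate. The fallback is convergent, so that the electrophile is only a dimer and the long chain is formed in one coupling. It sets out from 2 and from 9. Condensation of excess 2 with aqueous formaldehyde (0.5 equiv) in dilute aq. NaOH at 0 °C should give the symmetrical methylene-bis(butyrylphloroglucinol) rings C–D dimer F2. The dimer Mannich base 10 (prepared from 9 as in the first stage of step 6) is then heated with an excess of F2 in 1,4-dioxane at 80 °C, which comes back to the route at 13. Compounds 11 and 12 are then not needed.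

Third, step 8. The iminium ion may attack bridged ring carbons of the tetramer (transaminomethylation with chain cleavage), and the zwitterionic product may lose amine and self-condense during isolation. The fallback brings in the one-carbon unit at the aldehyde oxidation level, so that a stable intermediate can be purified and the amine is formed without heat. It sets out from 13, whose single free ring carbon is formylated under Vilsmeier conditions (POCl3, DMF, EtOAc, 0 °C to rt; aqueous hydrolysis) to give the ring C aldehyde F3. Reductive amination of F3 with dimethylamine and NaBH(OAc)3 (THF, AcOH, rt), in which the hydrogen-bonded aryl ketones should stay untouched, comes back to the route at 14.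

Further compounds
F1 | step 9 | rings B–C–D–E–F pentamer with one free carbon on ring B | CCCC(=O)c1c(O)c(Cc5c(O)cc(O)c(C(=O)CCC)c5O)c(O)c(Cc2c(O)c(Cc3c(O)c(Cc4c(O)c(C)c(O)c(C(=O)CCC)c4O)c(O)c(C(=O)CCC)c3O)c(O)c(C(=O)CCC)c2O)c1O
F2 | step 7 | rings C–D dimer, 1-{3-[(3-butanoyl-2,4,6-trihydroxyphenyl)methyl]-2,4,6-trihydroxyphenyl}butan-1-one | CCCC(=O)c1c(O)cc(O)c(Cc2c(O)cc(O)c(C(=O)CCC)c2O)c1O
F3 | step 8 | ring C aldehyde: tetramer 13 with a formyl group on the free carbon of ring C | CCCC(=O)c1c(O)c(C=O)c(O)c(Cc2c(O)c(Cc3c(O)c(Cc4c(O)c(C)c(O)c(C(=O)CCC)c4O)c(O)c(C(=O)CCC)c3O)c(O)c(C(=O)CCC)c2O)c1O
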